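**Plan**

- Retrosynthesis (prostanoid numbering: C1 ester carbon, ring C8–C12, C9 the ketone): first the C12 O–acetyl bond and the C7=C8 double bond are cut (aldol condensation with a C1–C7 (Z)-enal). Then the C10–Cl and C12–O bonds of the ring are cut together, then the C10–S bond of the sulfinyl enone so revealed, and last the C12–C13 bond to the octenyl chain.
- Enabling feature: in the five-membered ring the chlorine on C10 and the oxygen on C12 lie 1,3 across the C10=C11 double bond, the imprint of a [2,3] shift of a sulfoxide placed on C10.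
- Forward: the ring is bought as 3-ethoxycyclopent-2-enone and no ring is formed. The lower chain is joined first (C12–C13), then sulfur (C10), then chlorine and oxygen in one operation, and the upper chain last (C7=C8).
- Stereochemistry: C12, the only stereocentre, is set by chirality transfer from the sulfur of (1R,2S,5R)-menthyl (S)-p-toluenesulfinate. 14Z is bought with (Z)-oct-2-en-1-ol, 5Z comes from a Lindlar reduction, and 7E from thermodynamic control in the elimination.

Key step: step 8

Remark on the chemistry: the zinc chelate model of step 8 is assumed to hold; a geometric check of that model shows that the (S)-sulfoxide then leads to the C12 configuration of the target.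

Remark on the chemistry: the C1–C7 unit is drawn from hex-5-ynoic acid, not its methyl ester, because the carboxylate protects itself while the acetylide is formed.

Remark on the chemistry: the ring stereocentre of compounds 5–9 is racemic and that of 12 and 13 is an epimer mixture; this is harmless because the centre becomes planar in step 8.

**Route**

Step 1
Reactants: 1 (Z)-oct-2-en-1-ol
Product: 2 (Z)-1-bromooct-2-ene
Conditions: CBr4, PPh3, CH2Cl2, 0 °C
Reagents that add atoms: carbon tetrabromide, BrC(Br)(Br)Br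
Why: Appel bromination of a primary allylic alcohol proceeds by SN2 at low temperature, so neither allylic transposition nor loss of the Z geometry is expected.

Step 2
Reactants: 3 3-ethoxycyclopent-2-en-1-one; 2 (Z)-1-bromooct-2-ene
Product: 5 3-ethoxy-5-[(Z)-oct-2-en-1-yl]cyclopent-2-en-1-one (racemic), via lithium enolate 4 (not isolated)
Conditions: LiN(i-Pr)2, THF, −78 °C; then 2, DMPU, −78 → −20 °C
Reagents that add atoms: none
Why: Stork–Danheiser alkylation, in which the kinetic alpha-prime enolate of the vinylogous ester attacks the primary allylic bromide by SN2; the new centre is racemic and is erased in step 8.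

Step 3
Reactants: 5 3-ethoxy-5-[(Z)-oct-2-en-1-yl]cyclopent-2-en-1-one
Product: 7 4-[(Z)-oct-2-en-1-yl]cyclopent-2-en-1-one (racemic), via allylic alcohol 6 (not isolated)
Conditions: LiAlH4, Et2O, 0 °C; then 1 M aq. HCl, rt
Reagents that add atoms: water, O
Why: second half of the Stork–Danheiser enone transposition, 1,2-hydride reduction followed by acid hydrolysis of the enol ether with loss of the allylic hydroxyl, which moves the carbonyl and leaves the side chain on C4.

Step 4
Reactants: 7 4-[(Z)-oct-2-en-1-yl]cyclopent-2-en-1-one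
Product: 8 2-iodo-4-[(Z)-oct-2-en-1-yl]cyclopent-2-en-1-one (racemic)
Conditions: I2, pyridine, CH2Cl2, 0 °C → rt, dark
Reagents that add atoms: iodine, II
Why: pyridine-mediated alpha-iodination of an enone (conjugate addition of pyridine, iodination of the enolate, elimination) is selective for the enone and leaves the isolated Z-alkene alone.

Step 5
Reactants: 8 2-iodo-4-[(Z)-oct-2-en-1-yl]cyclopent-2-en-1-one
Product: 9 6-iodo-8-[(Z)-oct-2-en-1-yl]-1,4-dioxaspiro[4.4]non-6-ene (racemic)
Conditions: (Me3SiOCH2)2, Me3SiOTf (cat.), CH2Cl2, −78 → −20 °C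
Reagents that add atoms: 1,2-bis(trimethylsilyloxy)ethane, C[Si](C)(C)OCCO[Si](C)(C)C
Why: silyl triflate-catalysed acetalisation at low temperature masks the carbonyl for the metalation that follows without moving the ring double bond.

Step 6
Reactants: 9 6-iodo-8-[(Z)-oct-2-en-1-yl]-1,4-dioxaspiro[4.4]non-6-ene; 10 (1R,2S,5R)-menthyl (S)-p-toluenesulfinate
Product: 12 8-[(Z)-oct-2-en-1-yl]-6-[(S)-p-tolylsulfinyl]-1,4-dioxaspiro[4.4]non-6-ene (sulfur S; both C8 epimers), via vinyllithium 11 (not isolated)
Conditions: n-BuLi, THF, −78 °C; cannulated into 10, THF, −78 °C; then H2O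
Reagents that add atoms: none
Why: iodine–lithium exchange followed by the Andersen sulfoxide synthesis, in which the vinyllithium displaces mentholate at sulfur with inversion; the sulfur stereocentre is thereby fixed, and its descriptor stays S only because the priorities change.

Step 7
Reactants: 12 8-[(Z)-oct-2-en-1-yl]-6-[(S)-p-tolylsulfinyl]-1,4-dioxaspiro[4.4]non-6-ene
Product: 13 4-[(Z)-oct-2-en-1-yl]-2-[(S)-p-tolylsulfinyl]cyclopent-2-en-1-one (sulfur S; both C4 epimers)
Conditions: TsOH·H2O (cat.), acetone–H2O, rt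
Reagents that add atoms: water, O
Why: mild hydrolysis of the dioxolane with a non-nucleophilic acid frees the enone without racemising sulfur, which needs a nucleophilic counter-ion such as chloride.

Step 8
Reactants: 13 4-[(Z)-oct-2-en-1-yl]-2-[(S)-p-tolylsulfinyl]cyclopent-2-en-1-one; 14 N-chlorosuccinimide
Product: 19 (4S)-2-chloro-4-hydroxy-4-[(Z)-oct-2-en-1-yl]cyclopent-2-en-1-one, via lithium dienolate 15 (not isolated), via bromozinc dienolate 16 (not isolated), via alpha-chloro allylic sulfoxide 17 (not isolated), via sulfenate ester 18 (not isolated)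
Conditions: LiN(SiMe3)2 (1.05 equiv), THF, −78 → −40 °C; ZnBr2 (1.1 equiv), −78 °C; 14, −78 → 0 °C; then P(OMe)3, MeOH, 0 °C → rt
Reagents that add atoms: none
Why: Proposed new method: LiN(SiMe3)2 should remove the C12 proton, because the resulting cyclopentadienolate is a vinylogous beta-keto sulfoxide enolate and far more stabilised than the cross-conjugated C8 enolate, so both C12 epimers of 13 converge on one planar anion 15, which ZnBr2 locks as the six-membered O–Zn–O chelate 16. N-Chlorosuccinimide then chlorinates C10 from the face of the sulfur lone pair, opposite the p-tolyl group, giving the allylic sulfoxide 17 with sulfur pushed to the tolyl face; the suprafacial [2,3]-sigmatropic (Mislow–Evans) shift carries the sulfinyl oxygen to C12 on that same face, and P(OMe)3 cleaves the sulfenate 18. The closest known reactions are the Mislow–Evans transposition of allylic sulfoxides made by base deconjugation of alpha-sulfinyl enones and enoates, and the alpha-chlorination of beta-keto sulfoxides; their union in one flask with chlorine as the deconjugating electrophile is new. No ring is closed; the C10–Cl and C12–O bonds are formed. The one new stereocentre, C12, is controlled by the sulfur stereocentre through the chelate, and in this model the (S)-sulfoxide delivers oxygen to the face drawn for 19. The step needs C12 over C8 deprotonation (secured by the sulfinyl-stabilised extended enolate under equilibrating conditions), alpha over gamma chlorination (secured by the higher electron density at C10) and face selectivity (secured by the rigid zinc chelate), while conjugation of the new chloroenone and the thiophile pull the sulfoxide–sulfenate equilibrium forward.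

Step 9
Reactants: 19 (4S)-2-chloro-4-hydroxy-4-[(Z)-oct-2-en-1-yl]cyclopent-2-en-1-one
Product: 20 (4S)-2-chloro-4-[(Z)-oct-2-en-1-yl]-4-(triethylsilyloxy)cyclopent-2-en-1-one
Conditions: Et3SiOTf, 2,6-lutidine, CH2Cl2, −78 → 0 °C
Reagents that add atoms: triethylsilyl triflate, CC[Si](CC)(CC)OS(=O)(=O)C(F)(F)F
Why: a silyl triflate with a hindered pyridine base silylates even a tertiary carbinol, and the weak base does not enolise the chloroenone.

Step 10
Reactants: 21 hex-5-ynoic acid
Product: 23 7-hydroxyhept-5-ynoic acid, via dilithium salt 22 (not isolated)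
Conditions: n-BuLi (2.1 equiv), THF, −78 → 0 °C; (CH2O)n, 0 °C → rt; then aq. HCl
Reagents that add atoms: paraformaldehyde (as formaldehyde), C=O
Why: the carboxylate–acetylide dianion adds to formaldehyde at the acetylide carbon only, a standard hydroxymethylation of a terminal alkyne that supplies C7.

Step 11
Reactants: 23 7-hydroxyhept-5-ynoic acid
Product: 24 methyl 7-hydroxyhept-5-ynoate
Conditions: MeOH, H2SO4 (cat.), reflux
Reagents that add atoms: methanol, CO
Why: Fischer esterification in excess methanol converts the acid into the methyl ester of the target and leaves the propargylic alcohol untouched.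

Step 12
Reactants: 24 methyl 7-hydroxyhept-5-ynoate
Product: 25 methyl (Z)-7-hydroxyhept-5-enoate
Conditions: H2 (1 atm), Pd/CaCO3 poisoned with Pb(OAc)2, quinoline, EtOAc, rt
Reagents that add atoms: none
Why: Lindlar semi-hydrogenation adds hydrogen syn to the alkyne and stops at the alkene, which sets the 5Z geometry.

Step 13
Reactants: 25 methyl (Z)-7-hydroxyhept-5-enoate
Product: 26 methyl (Z)-7-oxohept-5-enoate
Conditions: MnO2 (activated, excess), CH2Cl2, 0 °C → rt; used at once
Reagents that add atoms: none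
Why: heterogeneous allylic oxidation with MnO2 is neutral, so the sensitive (Z)-enal should form without isomerisation if it is filtered and used directly.

Step 14
Reactants: 20 (4S)-2-chloro-4-[(Z)-oct-2-en-1-yl]-4-(triethylsilyloxy)cyclopent-2-en-1-one; 26 methyl (Z)-7-oxohept-5-enoate
Product: 28 methyl (5Z,12S,14Z)-10-chloro-7-hydroxy-9-oxo-12-(triethylsilyloxy)prosta-5,10,14-trien-1-oate (C12 spatially as in 20; mixture at C7 and C8), via lithium enolate 27 (not isolated)
Conditions: LiN(i-Pr)2, THF, −78 °C; then 26, −78 °C; AcOH quench at −78 °C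
Reagents that add atoms: none
Why: aldol addition of the kinetic C8 enolate to the aldehyde, which outruns attack on the ester; loss of the beta-silyloxy group is blocked because it would give a cyclopentadienone, and the new C7 and C8 centres are removed in step 15.

Step 15
Reactants: 28 methyl (5Z,12S,14Z)-10-chloro-7-hydroxy-9-oxo-12-(triethylsilyloxy)prosta-5,10,14-trien-1-oate
Product: 30 methyl (5Z,7E,12R,14Z)-10-chloro-9-oxo-12-(triethylsilyloxy)prosta-5,7,10,14-tetraen-1-oate, via C7 mesylate 29 (not isolated)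
Conditions: MsCl, Et3N (excess), CH2Cl2, −20 °C → rt
Reagents that add atoms: none
Why: mesylation followed by E1cB elimination through the C8 enolate gives the cross-conjugated dienone, and the reversible enolate step should favour the 7E isomer, in which the C7 hydrogen and not C6 faces the C9 carbonyl.

Step 16
Reactants: 30 methyl (5Z,7E,12R,14Z)-10-chloro-9-oxo-12-(triethylsilyloxy)prosta-5,7,10,14-tetraen-1-oate
Product: 31 methyl (5Z,7E,12R,14Z)-10-chloro-12-hydroxy-9-oxoprosta-5,7,10,14-tetraen-1-oate
Conditions: HF·pyridine, pyridine, THF, 0 °C → rt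
Reagents that add atoms: none
Why: buffered fluoride cleavage of the triethylsilyl ether is mild enough for the chlorodienone and the Z-olefins, unlike basic fluoride sources.

Step 17
Reactants: 31 methyl (5Z,7E,12R,14Z)-10-chloro-12-hydroxy-9-oxoprosta-5,7,10,14-tetraen-1-oate
Product: 32 methyl (5Z,7E,12R,14Z)-12-acetoxy-10-chloro-9-oxoprosta-5,7,10,14-tetraen-1-oate
Conditions: Ac2O, DMAP, Et3N, CH2Cl2, rt
Reagents that add atoms: acetic anhydride, CC(=O)OC(C)=O
Why: DMAP-catalysed acylation acetylates the tertiary C12 carbinol with retention, since the C–O bond is not touched.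

**Compound list**

1 | (Z)-oct-2-en-1-ol | CCCCC/C=C\CO | starting material
2 | (Z)-1-bromooct-2-ene | CCCCC/C=C\CBr | intermediate
3 | 3-ethoxycyclopent-2-en-1-one | CCOC1=CC(=O)CC1 | starting material
4 | lithium 3-ethoxycyclopenta-1,3-dien-1-olate (kinetic enolate of 3) | CCOC1=CC(O[Li])=CC1 | intermediate
5 | 3-ethoxy-5-[(Z)-oct-2-en-1-yl]cyclopent-2-en-1-one (racemic) | CCCCC/C=C\CC1CC(OCC)=CC1=O | intermediate
6 | 3-ethoxy-5-[(Z)-oct-2-en-1-yl]cyclopent-2-en-1-ol (isomer mixture) | CCCCC/C=C\CC1CC(OCC)=CC1O | intermediate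
7 | 4-[(Z)-oct-2-en-1-yl]cyclopent-2-en-1-one (racemic) | CCCCC/C=C\CC1C=CC(=O)C1 | intermediate
8 | 2-iodo-4-[(Z)-oct-2-en-1-yl]cyclopent-2-en-1-one (racemic) | CCCCC/C=C\CC1C=C(I)C(=O)C1 | intermediate
9 | 6-iodo-8-[(Z)-oct-2-en-1-yl]-1,4-dioxaspiro[4.4]non-6-ene (racemic) | CCCCC/C=C\CC1C=C(I)C2(C1)OCCO2 | intermediate
10 | (1R,2S,5R)-menthyl (S)-p-toluenesulfinate | CC(C)[C@@H]1CC[C@@H](C)C[C@H]1O[S@](=O)c1ccc(C)cc1 | starting material
11 | 6-lithio-8-[(Z)-oct-2-en-1-yl]-1,4-dioxaspiro[4.4]non-6-ene | [Li]C1=CC(C/C=C\CCCCC)CC12OCCO2 | intermediate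
12 | 8-[(Z)-oct-2-en-1-yl]-6-[(S)-p-tolylsulfinyl]-1,4-dioxaspiro[4.4]non-6-ene (both C8 epimers) | Cc1ccc(cc1)[S@](=O)C1=CC(C/C=C\CCCCC)CC12OCCO2 | intermediate
13 | 4-[(Z)-oct-2-en-1-yl]-2-[(S)-p-tolylsulfinyl]cyclopent-2-en-1-one (both C4 epimers) | Cc1ccc(cc1)[S@](=O)C1=CC(C/C=C\CCCCC)CC1=O | intermediate
14 | N-chlorosuccinimide | O=C1CCC(=O)N1Cl | starting material
15 | lithium 4-[(Z)-oct-2-en-1-yl]-2-[(S)-p-tolylsulfinyl]cyclopenta-1,3-dien-1-olate | Cc1ccc(cc1)[S@](=O)C1=C(O[Li])CC(C/C=C\CCCCC)=C1 | intermediate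
16 | bromozinc 4-[(Z)-oct-2-en-1-yl]-2-[(S)-p-tolylsulfinyl]cyclopenta-1,3-dien-1-olate | Cc1ccc(cc1)[S@](=O)C1=C(O[Zn]Br)CC(C/C=C\CCCCC)=C1 | intermediate
17 | (2R)-2-chloro-4-[(Z)-oct-2-en-1-yl]-2-[(S)-p-tolylsulfinyl]cyclopent-3-en-1-one | Cc1ccc(cc1)[S@](=O)[C@@]1(Cl)C=C(C/C=C\CCCCC)CC1=O | intermediate
18 | (4S)-2-chloro-4-[(Z)-oct-2-en-1-yl]-4-[(p-tolylsulfanyl)oxy]cyclopent-2-en-1-one | CCCCC/C=C\C[C@@]1(OSc2ccc(C)cc2)C=C(Cl)C(=O)C1 | intermediate
19 | (4S)-2-chloro-4-hydroxy-4-[(Z)-oct-2-en-1-yl]cyclopent-2-en-1-one | CCCCC/C=C\C[C@@]1(O)C=C(Cl)C(=O)C1 | intermediate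
20 | (4S)-2-chloro-4-[(Z)-oct-2-en-1-yl]-4-(triethylsilyloxy)cyclopent-2-en-1-one | CCCCC/C=C\C[C@@]1(O[Si](CC)(CC)CC)C=C(Cl)C(=O)C1 | intermediate
21 | hex-5-ynoic acid | C#CCCCC(=O)O | starting material
22 | lithium 6-lithiohex-5-ynoate | [Li]C#CCCCC(=O)O[Li] | intermediate
23 | 7-hydroxyhept-5-ynoic acid | OCC#CCCCC(=O)O | intermediate
24 | methyl 7-hydroxyhept-5-ynoate | COC(=O)CCCC#CCO | intermediate
25 | methyl (Z)-7-hydroxyhept-5-enoate | COC(=O)CCC/C=C\CO | intermediate
26 | methyl (Z)-7-oxohept-5-enoate | COC(=O)CCC/C=C\C=O | intermediate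
27 | lithium C8 enolate of 20 (C12 as in 20) | CCCCC/C=C\C[C@@]1(O[Si](CC)(CC)CC)C=C(Cl)C(O[Li])=C1 | intermediate
28 | methyl (5Z,12S,14Z)-10-chloro-7-hydroxy-9-oxo-12-(triethylsilyloxy)prosta-5,10,14-trien-1-oate (mixture at C7 and C8) | CCCCC/C=C\C[C@@]1(O[Si](CC)(CC)CC)C=C(Cl)C(=O)C1C(O)/C=C\CCCC(=O)OC | intermediate
29 | methyl (5Z,12S,14Z)-10-chloro-7-(methylsulfonyloxy)-9-oxo-12-(triethylsilyloxy)prosta-5,10,14-trien-1-oate (mixture at C7 and C8) | CCCCC/C=C\C[C@@]1(O[Si](CC)(CC)CC)C=C(Cl)C(=O)C1C(OS(C)(=O)=O)/C=C\CCCC(=O)OC | intermediate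
30 | methyl (5Z,7E,12R,14Z)-10-chloro-9-oxo-12-(triethylsilyloxy)prosta-5,7,10,14-tetraen-1-oate | CCCCC/C=C\C[C@@]1(O[Si](CC)(CC)CC)C=C(Cl)C(=O)/C1=C/C=C\CCCC(=O)OC | intermediate
31 | methyl (5Z,7E,12R,14Z)-10-chloro-12-hydroxy-9-oxoprosta-5,7,10,14-tetraen-1-oate | CCCCC/C=C\C[C@@]1(O)C=C(Cl)C(=O)/C1=C/C=C\CCCC(=O)OC | intermediate
32 | methyl (5Z,7E,12R,14Z)-12-acetoxy-10-chloro-9-oxoprosta-5,7,10,14-tetraen-1-oate | CCCCC/C=C\C[C@@]1(OC(C)=O)C=C(Cl)C(=O)/C1=C/C=C\CCCC(=O)OC | target

**Count and risks**

Total step count: 17. Longest linear sequence: 13 steps (steps 1–9, then 14–17); the enal branch (steps 10–13) has 4 steps.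

Steps most likely to fail:

1. Step 8. The base may deprotonate C8 instead of C12, chlorine may enter at C12 or on the wrong face of the dienolate, or the phosphite may reduce the chlorosulfoxide before it rearranges. The fallback separates the two events and uses known chemistry; it sets out from 13 and comes back at 19. Treating 13 with Et3N and P(OMe)3 in MeOH should deconjugate it to the allylic sulfoxide 4-[(Z)-oct-2-en-1-yl]-2-(p-tolylsulfinyl)cyclopent-3-en-1-one F1. Its Mislow–Evans shift gives the sulfenate 4-[(Z)-oct-2-en-1-yl]-4-[(p-tolylsulfanyl)oxy]cyclopent-2-en-1-one F2, which is cleaved in the same flask to (4S)-4-hydroxy-4-[(Z)-oct-2-en-1-yl]cyclopent-2-en-1-one F3. If the transfer from sulfur is incomplete, the enantiomers would be separated on a chiral stationary phase. Nucleophilic epoxidation (t-BuOOH, DBU, CH2Cl2, 0 °C) would give 2,3-epoxy-4-hydroxy-4-[(Z)-oct-2-en-1-yl]cyclopentan-1-one F4. HCl in THF at 0 °C should open the epoxide at C10 to the chlorohydrin 2-chloro-3,4-dihydroxy-4-[(Z)-oct-2-en-1-yl]cyclopentan-1-one F5, which loses water to give 19.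

2. Step 15. The allylic C7 mesylate may be displaced by chloride before it eliminates, or geometric control may be lost (7E against 7Z, or drift of 5Z to 5E). The fallback changes the leaving group and the order of events; it sets out from 28 and comes back at the target 32, replacing steps 15–17. HF·pyridine would desilylate 28 to the diol methyl (5Z,14Z)-10-chloro-7,12-dihydroxy-9-oxoprosta-5,10,14-trien-1-oate F6. Ac2O, DMAP and pyridine would then acetylate both hydroxyls to the diacetate methyl (5Z,14Z)-7,12-diacetoxy-10-chloro-9-oxoprosta-5,10,14-trien-1-oate F7, which should lose acetic acid across C7–C8 by E1cB in the same flask to give 32.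

3. Step 2. Proton exchange between enolate and product may cause dialkylation, or the allylic bromide may react with allylic transposition or erosion of its Z geometry. The fallback carries the chain as an alkyne and sets the olefin geometry afterwards; it sets out from 3 and comes back at 5. The enolate 4 would be alkylated with commercial 1-bromooct-2-yne to give 3-ethoxy-5-(oct-2-yn-1-yl)cyclopent-2-en-1-one F8. Lindlar semi-hydrogenation (H2, Pd/CaCO3 poisoned with Pb(OAc)2, quinoline) would then give 5, the vinylogous ester double bond being inert under these conditions.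

**Further compounds**

F1 | step 8 | 4-[(Z)-oct-2-en-1-yl]-2-(p-tolylsulfinyl)cyclopent-3-en-1-one (sulfur as in 13) | Cc1ccc(cc1)[S@](=O)C1C=C(C/C=C\CCCCC)CC1=O
F2 | step 8 | (4S)-4-[(Z)-oct-2-en-1-yl]-4-[(p-tolylsulfanyl)oxy]cyclopent-2-en-1-one | CCCCC/C=C\C[C@@]1(OSc2ccc(C)cc2)C=CC(=O)C1
F3 | step 8 | (4S)-4-hydroxy-4-[(Z)-oct-2-en-1-yl]cyclopent-2-en-1-one | CCCCC/C=C\C[C@@]1(O)C=CC(=O)C1
F4 | step 8 | 2,3-epoxy-4-hydroxy-4-[(Z)-oct-2-en-1-yl]cyclopentan-1-one (carbinol carbon as in F3) | CCCCC/C=C\C[C@@]1(O)C2OC2C(=O)C1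
F5 | step 8 | 2-chloro-3,4-dihydroxy-4-[(Z)-oct-2-en-1-yl]cyclopentan-1-one (carbinol carbon as in F3) | CCCCC/C=C\C[C@@]1(O)C(O)C(Cl)C(=O)C1
F6 | step 15 | methyl (5Z,14Z)-10-chloro-7,12-dihydroxy-9-oxoprosta-5,10,14-trien-1-oate (C12 as in 28) | CCCCC/C=C\C[C@@]1(O)C=C(Cl)C(=O)C1C(O)/C=C\CCCC(=O)OC
F7 | step 15 | methyl (5Z,14Z)-7,12-diacetoxy-10-chloro-9-oxoprosta-5,10,14-trien-1-oate (C12 as in 28) | CCCCC/C=C\C[C@@]1(OC(C)=O)C=C(Cl)C(=O)C1C(OC(C)=O)/C=C\CCCC(=O)OC
F8 | step 2 | 3-ethoxy-5-(oct-2-yn-1-yl)cyclopent-2-en-1-one | CCCCCC#CCC1CC(OCC)=CC1=O
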